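## Retrosynthetic overview

Icetexane numbering is used: ring A is C1–C5 and C10, ring B is C5–C10 and C20, ring C is C8, C9 and C11–C14. The strategy rests on ring A. Quaternary C4 (C18 methyl, C19 carboxyl) lies para to oxygenated C1, and C19 returns to C5 through O and the single carbon C6, which bears the exocyclic C6=C7 bond. Ring A plus the lactone is therefore a 4-methyl-4-carboxycyclohexa-2,5-dienone whose carboxyl is esterified with a C6≡C7 ethynyl group.
Late stage: the C1 alcohol comes from a ketone and the hydroxyquinone from a trimethoxyarene. Ring B is cut at C10=C20 (aldol condensation) and at C7–C8 (Suzuki coupling), which gives a ring C bromo aldehyde and a ring A/lactone alkenyl boronate.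
The boronate is cut at C5–C6 and C7–B. It comes from an enantioselective copper-catalysed borylative cyclisation of the prochiral ethynyl dienone ester, which is made from benzoic acid by Birch methylation, O-alkynylation and C–H oxidation.
Ring order: A (from benzoic acid), lactone (key step), C (preformed arene, coupled on), B (aldol), and finally oxidation of ring C.

Key step: step 5

Assumption: no model predicts the sense of induction for this new tether. (R)-SEGPHOS is written, and its antipode is used instead if crystallographic correlation of the key-step product shows the mirror-image series.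

## Route

Step 1
Reactants: 1 benzoic acid
Product: 3 1-methylcyclohexa-2,5-diene-1-carboxylic acid, via dilithium dienediolate 2 (not isolated)
Conditions: Li (3.3 equiv), NH3(l)/THF, −78 °C; MeI (3 equiv), −78 °C; NH4Cl, then aq HCl to pH 2
Reagents that add atoms: methyl iodide, CI
Why: Birch reduction–alkylation, in which the carboxylate steers reduction to the 1,4-dihydro dianion, and this is methylated only at the ipso carbon to create the future C4 with C18 and C19 in place.

Step 2
Reactants: 3 1-methylcyclohexa-2,5-diene-1-carboxylic acid, 4 phenyl[(trimethylsilyl)ethynyl]iodonium triflate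
Product: 6 (trimethylsilyl)ethynyl 1-methylcyclohexa-2,5-diene-1-carboxylate, via sodium carboxylate 5 (not isolated)
Conditions: NaH (1.0 equiv), THF, 0 °C; solvent swap to CH2Cl2; 4 (1.1 equiv), −40 to 0 °C, dark
Reagents that add atoms: none
Why: O-alkynylation of a carboxylate by an alkynyl(aryl)iodonium salt, a known route to alkynyl carboxylates, in which the oxygen adds to the silyl-bearing alkyne carbon, iodobenzene leaves, and a fast 1,2-silyl shift of the alkylidene carbene outruns any insertion.

Step 3
Reactants: 6 (trimethylsilyl)ethynyl 1-methylcyclohexa-2,5-diene-1-carboxylate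
Product: 7 ethynyl 1-methylcyclohexa-2,5-diene-1-carboxylate
Conditions: TBAF (1.05 equiv), AcOH (1.5 equiv), THF, −78 to −30 °C; pH 7 buffer, cold work-up
Reagents that add atoms: none
Why: Fluoride-induced protiodesilylation of an alkynylsilane, with acetic acid protonating the acetylide at once so that no basic or nucleophilic species is left to attack the acyl carbon, which is shielded by the quaternary centre.

Step 4
Reactants: 7 ethynyl 1-methylcyclohexa-2,5-diene-1-carboxylate
Product: 8 ethynyl 1-methyl-4-oxocyclohexa-2,5-diene-1-carboxylate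
Conditions: Rh2(cap)4 (1 mol %), t-BuOOH (5.5 M in decane, 5 equiv), 4 Å sieves, CH2Cl2, 0 °C to rt, no carbonate base
Reagents that add atoms: tert-butyl hydroperoxide, CC(C)(C)OO
Why: Dirhodium-catalysed allylic C–H oxidation by tert-butylperoxyl radicals, which take the weak doubly allylic C–H bond while the alkyne offers no abstractable hydrogen; the oxidation is placed after esterification because the free dienone acid would lose CO2 and aromatise.

Step 5
Reactants: 8 ethynyl 1-methyl-4-oxocyclohexa-2,5-diene-1-carboxylate
Product: 10 (3E,3aR,7aS)-7a-methyl-3-[(4,4,5,5-tetramethyl-1,3,2-dioxaborolan-2-yl)methylidene]-3a,4-dihydro-2-benzofuran-1,5(3H,7aH)-dione (cis-fused, 4S,5R in icetexane numbering), via alkenylcopper intermediate 9 (not isolated)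
Conditions: CuCl (10 mol %), NaOt-Bu (9 mol %), (R)-SEGPHOS (11 mol %), B2pin2 (1.1 equiv), THF, rt, 30 min; then 8 and t-BuOH (1.5 equiv) by syringe pump, −20 °C
Reagents that add atoms: bis(pinacolato)diboron, CC1(C)OB(OC1(C)C)B1OC(C)(C)C(C)(C)O1
Why: Proposed new method: the ligated Cu–Bpin species made from CuOt-Bu and B2pin2 should add syn across the terminal ynol ester with boron on the unhindered C7 and copper on the oxygen-bearing C6 (9); this alkenylcopper then adds to the β-carbon C5 of one enone arm, and t-BuOH protonates the copper enolate at C10 and returns CuOt-Bu. The closest known reaction type is the copper-catalysed enantioselective borylative cyclisation of cyclohexadienones that carry the alkyne on a propargyl ether tether, and the acyloxy (ynol ester) tether is the untested element. The lactone ring (C4, C19, O, C6, C5) closes 5-exo-trig, and the two-atom tether can deliver C6 only to the face of ring A that holds C19, so the fusion must be cis. C4 and C5 are created together, with the chiral bisphosphine on copper deciding which enantiotopic arm is attacked, while syn addition fixes the E geometry with boron cis to C5. The step needs alkyne-over-enone chemoselectivity (both β-carbons are neopentyl next to C4), boron-at-C7 regioselectivity (terminal alkyne, and only copper at C6 can cyclise) and survival of the acyl group (pivalate-like shielding, and NaOt-Bu kept below CuCl so that no free alkoxide is present). The kinetic cost is rotation of the ester into its less populated E rotamer before closure, which is why the proton source is hindered and fed slowly.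

Step 6
Reactants: 10 bicyclic enone alkenyl boronate
Product: 11 (3E,3aR,7aS)-7a-methyl-3-[(4,4,5,5-tetramethyl-1,3,2-dioxaborolan-2-yl)methylidene]hexahydro-2-benzofuran-1,5-dione
Conditions: Cu(OAc)2·H2O (5 mol %), 1,2-bis(diphenylphosphino)benzene (5 mol %), (EtO)2MeSiH (1.5 equiv), t-BuOH (1.5 equiv), toluene, 0 °C
Reagents that add atoms: none
Why: Copper hydride conjugate reduction (Stryker type), in which hydride goes to C3 of the only electron-poor alkene, while the donor-substituted trisubstituted alkenyl boronate, the enol lactone and both stereocentres are left untouched.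

Step 7
Reactants: 12 1,2,4-trimethoxybenzene
Product: 14 2-(2,3,6-trimethoxyphenyl)propan-2-ol, via aryllithium 13 (not isolated)
Conditions: n-BuLi (1.1 equiv), THF, 0 °C to rt; acetone (1.5 equiv), −78 °C to rt; H2O
Reagents that add atoms: acetone, CC(C)=O
Why: Directed ortho-lithiation at the position flanked by two methoxy groups, followed by 1,2-addition to acetone, installs the three isopropyl carbons at the future C13.

Step 8
Reactants: 14 2-(2,3,6-trimethoxyphenyl)propan-2-ol
Product: 15 3-isopropyl-1,2,4-trimethoxybenzene
Conditions: Et3SiH (2.5 equiv), TFA (5 equiv), CH2Cl2, 0 °C to rt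
Reagents that add atoms: none
Why: Ionic hydrogenation, in which the tertiary benzylic cation stabilised by two ortho methoxy groups is trapped by silane hydride, and any isopropenyl arene formed by elimination re-enters through the same cation.

Step 9
Reactants: 15 3-isopropyl-1,2,4-trimethoxybenzene
Product: 16 1-bromo-3-isopropyl-2,4,5-trimethoxybenzene
Conditions: NBS (1.02 equiv), MeCN, 0 °C
Reagents that add atoms: N-bromosuccinimide, O=C1CCC(=O)N1Br
Why: Electrophilic aromatic bromination at C5 of 15 (future C8), which is activated by one ortho and one para methoxy group, whereas the other free position has only one ortho methoxy donor.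

Step 10
Reactants: 16 1-bromo-3-isopropyl-2,4,5-trimethoxybenzene
Product: 18 2-bromo-4-isopropyl-3,5,6-trimethoxybenzaldehyde, via chloro(methoxy)methyl arene 17 (not isolated)
Conditions: Cl2CHOMe (1.5 equiv), TiCl4 (2 equiv), CH2Cl2, −78 to 0 °C; ice water
Reagents that add atoms: dichloromethyl methyl ether, COC(Cl)Cl; water, O
Why: Rieche formylation at the last free ring position (future C9), assisted by titanium coordination to the neighbouring methoxy group, places C20 as the aldehyde next to the bromide.

Step 11
Reactants: 11 saturated keto lactone alkenyl boronate, 18 2-bromo-4-isopropyl-3,5,6-trimethoxybenzaldehyde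
Product: 19 2-{(E)-[(3aR,7aS)-7a-methyl-1,5-dioxohexahydro-2-benzofuran-3(1H)-ylidene]methyl}-4-isopropyl-3,5,6-trimethoxybenzaldehyde
Conditions: Pd(OAc)2 (5 mol %), SPhos (10 mol %), K3PO4 (2.5 equiv), toluene/H2O 20:1, 60 °C
Reagents that add atoms: none
Why: Suzuki–Miyaura coupling, in which the bulky biarylphosphine handles the doubly ortho-substituted bromide (activated by its ortho formyl group), the near-anhydrous phosphate spares the hindered enol lactone, and retention at C7 keeps the aryl group cis to C5.

Step 12
Reactants: 19 (E)-arylidene enol lactone keto aldehyde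
Product: 21 (4S,5R)-11,12,14-trimethoxy-1-oxo tetracycle (icetexa-6,8,10(20),11,13-pentaen-19,6-olide skeleton), via aldol adduct 20 (not isolated)
Conditions: pyrrolidine (20 mol %), AcOH (20 mol %), 4 Å sieves, toluene, 50 °C
Reagents that add atoms: none
Why: Intramolecular aldol condensation through the enamine of the C1 ketone, in which only C10 can reach C20 within a seven-membered ring (C2 would need a bridged nine-membered ring), dehydration is driven by conjugation with the arene, and C5, which is not acidified by the carbonyl, keeps its configuration.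

Step 13
Reactants: 21 trimethoxyarene tetracycle
Product: 22 (4S,5R)-12-methoxy-1-oxo-11,14-quinone tetracycle
Conditions: (NH4)2Ce(NO3)6 (2.5 equiv), MeCN/H2O 4:1, 0 °C, short contact
Reagents that add atoms: water, O
Why: Oxidative demethylation of a para-dimethoxyarene by ceric ammonium nitrate, in which the 11- and 14-methoxy groups are para to each other and collapse to the quinone through attack of water, while the 12-methoxy group remains as a vinylogous ester.

Step 14
Reactants: 22 12-methoxyquinone tetracycle
Product: 24 (4S,5R)-12-hydroxy-1-oxo-11,14-quinone tetracycle, via dichloroboryl ether 23 (not isolated)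
Conditions: BCl3 (1.5 equiv), CH2Cl2, −78 to −20 °C; pH 7 buffer
Reagents that add atoms: none
Why: Chelation-assisted Lewis acid ether cleavage, in which boron binds the C11 carbonyl and the adjacent methoxy oxygen so that chloride removes only this methyl group at low temperature, without touching the enol lactone or the enone.

Step 15
Reactants: 24 1-oxo hydroxyquinone
Product: 26 target (1R,4S,5R), via hydroquinone 25 (not isolated)
Conditions: CeCl3·7H2O (2 equiv), NaBH4 (2.5 equiv), MeOH/THF 1:1, −78 to −40 °C; pH 7 phosphate buffer, air, rt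
Reagents that add atoms: none
Why: Luche 1,2-reduction, in which the quinone is reduced transiently to the hydroquinone and restored by air at neutral pH, while hydride reaches C1 along the axial trajectory on the α face (past only H-3α and H-5α, with C19 axial on the β face) to give the equatorial 1β-alcohol; the step comes last because this allylic alcohol ionises easily.

## Compound list

1 | benzoic acid | O=C(O)c1ccccc1 | starting material
2 | dilithium dienediolate of 1,4-dihydrobenzoic acid | [Li+].[Li+].[O-]C([O-])=C1C=CCC=C1 | intermediate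
3 | 1-methylcyclohexa-2,5-diene-1-carboxylic acid | CC1(C(=O)O)C=CCC=C1 | intermediate
4 | phenyl[(trimethylsilyl)ethynyl]iodonium triflate | C[Si](C)(C)C#C[I+]c1ccccc1.[O-]S(=O)(=O)C(F)(F)F | starting material
5 | sodium 1-methylcyclohexa-2,5-diene-1-carboxylate | [Na+].[O-]C(=O)C1(C)C=CCC=C1 | intermediate
6 | (trimethylsilyl)ethynyl 1-methylcyclohexa-2,5-diene-1-carboxylate | C[Si](C)(C)C#COC(=O)C1(C)C=CCC=C1 | intermediate
7 | ethynyl 1-methylcyclohexa-2,5-diene-1-carboxylate | C#COC(=O)C1(C)C=CCC=C1 | intermediate
8 | ethynyl 1-methyl-4-oxocyclohexa-2,5-diene-1-carboxylate | C#COC(=O)C1(C)C=CC(=O)C=C1 | intermediate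
9 | (Z)-1-acyloxy-2-borylvinylcopper, boron and copper cis, phosphine on copper omitted | CC1(C)OB(OC1(C)C)/C=C(\[Cu])OC(=O)C1(C)C=CC(=O)C=C1 | intermediate
10 | (3E,3aR,7aS)-7a-methyl-3-[(pinacolatoboryl)methylidene]-3a,4-dihydro-2-benzofuran-1,5(3H,7aH)-dione | CC1(C)OB(OC1(C)C)/C=C2/OC(=O)[C@@]3(C)C=CC(=O)C[C@@H]23 | intermediate
11 | (3E,3aR,7aS)-7a-methyl-3-[(pinacolatoboryl)methylidene]hexahydro-2-benzofuran-1,5-dione | CC1(C)OB(OC1(C)C)/C=C2/OC(=O)[C@@]3(C)CCC(=O)C[C@@H]23 | intermediate
12 | 1,2,4-trimethoxybenzene | COc1ccc(OC)c(OC)c1 | starting material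
13 | 2,3,6-trimethoxyphenyllithium | [Li]c1c(OC)ccc(OC)c1OC | intermediate
14 | 2-(2,3,6-trimethoxyphenyl)propan-2-ol | CC(C)(O)c1c(OC)ccc(OC)c1OC | intermediate
15 | 3-isopropyl-1,2,4-trimethoxybenzene | COc1ccc(OC)c(C(C)C)c1OC | intermediate
16 | 1-bromo-3-isopropyl-2,4,5-trimethoxybenzene | COc1cc(Br)c(OC)c(C(C)C)c1OC | intermediate
17 | 1-bromo-2-[chloro(methoxy)methyl]-5-isopropyl-3,4,6-trimethoxybenzene | COC(Cl)c1c(Br)c(OC)c(C(C)C)c(OC)c1OC | intermediate
18 | 2-bromo-4-isopropyl-3,5,6-trimethoxybenzaldehyde | O=Cc1c(Br)c(OC)c(C(C)C)c(OC)c1OC | intermediate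
19 | (E)-arylidene enol lactone keto aldehyde (4S,5R) | O=Cc1c(OC)c(OC)c(C(C)C)c(OC)c1/C=C2/OC(=O)[C@@]3(C)CCC(=O)C[C@@H]23 | intermediate
20 | 20-hydroxy aldol adduct (4S,5R; C10 and C20 undefined) | COc1c(C(C)C)c(OC)c(OC)c2c1C=C4OC(=O)[C@@]3(C)CCC(=O)C(C2O)[C@@H]43 | intermediate
21 | (4S,5R)-11,12,14-trimethoxy-1-oxo tetracycle | COc1c(C(C)C)c(OC)c(OC)c2c1C=C4OC(=O)[C@@]3(C)CCC(=O)C(=C2)[C@@H]43 | intermediate
22 | (4S,5R)-12-methoxy-1-oxo-11,14-quinone | CC(C)C1=C(OC)C(=O)C2=C(C=C3OC(=O)[C@@]4(C)CCC(=O)C(=C2)[C@@H]34)C1=O | intermediate
23 | 12-O-dichloroboryl derivative of 24 | CC(C)C1=C(OB(Cl)Cl)C(=O)C2=C(C=C3OC(=O)[C@@]4(C)CCC(=O)C(=C2)[C@@H]34)C1=O | intermediate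
24 | (4S,5R)-12-hydroxy-1-oxo-11,14-quinone | CC(C)C1=C(O)C(=O)C2=C(C=C3OC(=O)[C@@]4(C)CCC(=O)C(=C2)[C@@H]34)C1=O | intermediate
25 | (1R,4S,5R)-1,11,12,14-tetrahydroxy hydroquinone form | CC(C)c1c(O)c(O)c2c(C=C3OC(=O)[C@@]4(C)CC[C@@H](O)C(=C2)[C@@H]34)c1O | intermediate
26 | target (1R,4S,5R) | CC(C)C1=C(O)C(=O)C2=C(C=C3OC(=O)[C@@]4(C)CC[C@@H](O)C(=C2)[C@@H]34)C1=O | target

## Step count

Total step count: 15. The longest linear sequence is 11 steps (steps 1–6 and 11–15, from benzoic acid). The arene branch is 4 steps (steps 7–10).

## Steps most likely to fail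

**1. Step 5 (Proposed new method).**
- What may go wrong:
  - protonation of the alkenylcopper before the ester has rotated into the closing rotamer, which gives plain hydroboration;
  - acyl cleavage with aromatisation of ring A;
  - competing conjugate borylation;
  - weak discrimination between the two enone arms.
- Fallback (known chemistry, from 3 back to 19): the tethered copper step is given up and C5–C6 is made intermolecularly.
  - Steglich esterification of 3 with 2-(trimethylsilyl)ethanol gives 2-(trimethylsilyl)ethyl 1-methylcyclohexa-2,5-diene-1-carboxylate F1.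
  - The conditions of step 4 then give 2-(trimethylsilyl)ethyl 1-methyl-4-oxocyclohexa-2,5-diene-1-carboxylate F2.
  - Rhodium-catalysed asymmetric conjugate alkynylation ([Rh(OAc)(C2H4)2]2, (S)-DTBM-SEGPHOS, (triisopropylsilyl)acetylene, dioxane) desymmetrises F2 to 2-(trimethylsilyl)ethyl (1S,6R)-1-methyl-4-oxo-6-[(triisopropylsilyl)ethynyl]cyclohex-2-ene-1-carboxylate F3. Attack is expected anti to the C18 methyl, on the side of the flatter ester, and the C5 epimer is removed by chromatography.
  - Copper hydride reduction as in step 6 gives 2-(trimethylsilyl)ethyl (1S,2R)-1-methyl-4-oxo-2-[(triisopropylsilyl)ethynyl]cyclohexane-1-carboxylate F4.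
  - TBAF in THF removes both silicon groups to give (1S,2S)-2-ethynyl-1-methyl-4-oxocyclohexane-1-carboxylic acid F5.
  - Palladium-catalysed cyclisation–coupling of this 4-alkynoic acid with bromide 18 (Pd(OAc)2, PPh3, K2CO3, DMSO, 60 °C) closes the lactone. The carboxylate attacks the arylpalladium-activated alkyne anti and 5-exo-dig, which sets the aryl group trans to the ring oxygen and gives 19 directly. Steps 2–6 and 11 are replaced.

**2. Step 4.**
- What may go wrong: hydration or perhydrolysis of the unprotected ynol ester during the oxidation, radical attack at the terminal alkyne, or fragmentation of the cyclohexadienyl radical with aromatisation.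
- Fallback (from 6 back to 8): the protecting-group order is changed so that the alkyne stays silylated while the ring is oxidised.
  - Compound 6 is oxidised at the doubly allylic CH2 (Rh2(cap)4/t-BuOOH, or CrO3 with 3,5-dimethylpyrazole) to (trimethylsilyl)ethynyl 1-methyl-4-oxocyclohexa-2,5-diene-1-carboxylate F6.
  - Only then is the C–Si bond cleaved with TBAF/AcOH at −78 °C, which gives 8 immediately before the key step. Step 3 is dropped.

**3. Step 15.**
- What may go wrong: hydride addition in a conjugate sense to the quinone-linked enone, incomplete return of the hydroquinone to the quinone, methanolysis of the enol lactone, ionisation of the new allylic alcohol, or poor facial selectivity at C1.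
- Fallback (from 24 back to 26): the quinone is taken out of play before any hydride is used.
  - Reductive acetylation of 24 (Zn, Ac2O, NaOAc, rt) gives the (4S,5R)-11,12,14-triacetoxy-1-oxo tetracycle F7.
  - Luche reduction now meets a single reducible carbonyl on a moderately electron-poor arene and gives the (1R,4S,5R)-11,12,14-triacetoxy-1-hydroxy tetracycle F8.
  - Mild methanolysis of the three aryl acetates (K2CO3, MeOH, 0 °C) under air passes through 25, which autoxidises to 26.

## Further compounds

F1 | step 5 | 2-(trimethylsilyl)ethyl 1-methylcyclohexa-2,5-diene-1-carboxylate | C[Si](C)(C)CCOC(=O)C1(C)C=CCC=C1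
F2 | step 5 | 2-(trimethylsilyl)ethyl 1-methyl-4-oxocyclohexa-2,5-diene-1-carboxylate | C[Si](C)(C)CCOC(=O)C1(C)C=CC(=O)C=C1
F3 | step 5 | 2-(trimethylsilyl)ethyl (1S,6R)-1-methyl-4-oxo-6-[(triisopropylsilyl)ethynyl]cyclohex-2-ene-1-carboxylate | C[Si](C)(C)CCOC(=O)[C@@]1(C)C=CC(=O)C[C@H]1C#C[Si](C(C)C)(C(C)C)C(C)C
F4 | step 5 | 2-(trimethylsilyl)ethyl (1S,2R)-1-methyl-4-oxo-2-[(triisopropylsilyl)ethynyl]cyclohexane-1-carboxylate | C[Si](C)(C)CCOC(=O)[C@@]1(C)CCC(=O)C[C@H]1C#C[Si](C(C)C)(C(C)C)C(C)C
F5 | step 5 | (1S,2S)-2-ethynyl-1-methyl-4-oxocyclohexane-1-carboxylic acid | OC(=O)[C@@]1(C)CCC(=O)C[C@H]1C#C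
F6 | step 4 | (trimethylsilyl)ethynyl 1-methyl-4-oxocyclohexa-2,5-diene-1-carboxylate | C[Si](C)(C)C#COC(=O)C1(C)C=CC(=O)C=C1
F7 | step 15 | (4S,5R)-11,12,14-triacetoxy-1-oxo tetracycle | CC(C)c1c(OC(C)=O)c(OC(C)=O)c2c(C=C3OC(=O)[C@@]4(C)CCC(=O)C(=C2)[C@@H]34)c1OC(C)=O
F8 | step 15 | (1R,4S,5R)-11,12,14-triacetoxy-1-hydroxy tetracycle | CC(C)c1c(OC(C)=O)c(OC(C)=O)c2c(C=C3OC(=O)[C@@]4(C)CC[C@@H](O)C(=C2)[C@@H]34)c1OC(C)=O
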